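The cyclopentane ring is disconnected at both bonds that tie its C2–C3 ethano unit to C1 (CHMe) and C4 (CH side chain). The key step exploits that C1 and C4 both sit on the spiro carbon C5: C1–C5–C4 plus two extra carbons is a cyclopentadiene whose termini take up acrolein, an ethylene equivalent, in one Diels–Alder reaction that closes the five-membered ring as a 7-spiro-norbornene. The etheno bridge is temporary: ozonolysis unzips it to a cis keto aldehyde, the acetyl carbon becomes the side chain, and stereoretentive decarbonylation deletes the formyl carbon, leaving methyl and side chain trans. The precursor is an enantioenriched 7-methoxy-1,3-dimethylspiro[4.5]deca-1,3,6-trien-8-one.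

Key step: step 4

Remark: 1-methoxybut-3-en-2-one (3) is taken to be commercially available.

Step 1
Reactants: 1 3-methylcyclopent-2-en-1-one
Product: 2 5-(hydroxymethylidene)-3-methylcyclopent-2-en-1-one
Conditions: LiN(iPr)2 (2.1 equiv), THF, −78 °C; HCO2Et, −78 to 0 °C; aq. HCl
Reagents that add atoms: ethyl formate CCOC=O
Why: Kinetic deprotonation at the α' CH2 and formylation of that enolate (crossed Claisen condensation) should place the formyl group, in its enol form, at C5 only; no stereocentre is formed.

Step 2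
Reactants: 2 5-(hydroxymethylidene)-3-methylcyclopent-2-en-1-one, 3 1-methoxybut-3-en-2-one
Product: 5 (5S)-7-methoxy-3-methylspiro[4.5]deca-2,6-diene-1,8-dione, via formyl diketone 4 (not isolated)
Conditions: cinchona-derived bifunctional squaramide (5 mol %, quinine or quinidine series chosen to give (S)-4), toluene, −20 °C; then TsOH·H2O (10 mol %), toluene, 60 °C
Reagents that add atoms: none
Why: Organocatalytic Michael addition of the cyclic 1,3-dicarbonyl to the vinyl ketone should set the quaternary carbon under catalyst control, and acid-catalysed aldol condensation of the methoxymethyl ketone CH2 onto the aldehyde closes ring A (Robinson-type spiroannulation), acid being used to avoid base-induced loss of the formyl group.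

Step 3
Reactants: 5 (5S)-7-methoxy-3-methylspiro[4.5]deca-2,6-diene-1,8-dione
Product: 7 (5S)-7-methoxy-1,3-dimethylspiro[4.5]deca-1,3,6-trien-8-one, via tertiary carbinol 6 (not isolated)
Conditions: LiN(iPr)2 (1.05 equiv), THF, −78 °C; MeLi (1.5 equiv), −78 to −40 °C; H2O; then camphorsulfonic acid (5 mol %), CH2Cl2, 0 °C
Reagents that add atoms: methyllithium [Li]C
Why: Kinetic α'-deprotonation masks the ring-A enone as its lithium dienolate so that MeLi should add 1,2 only to the cyclopentenone carbonyl (in situ enolate protection, organolithium addition); dehydration of the tertiary allylic alcohol can give only one endocyclic diene because the spiro carbon bears no hydrogen.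

Step 4
Reactants: 7 (5S)-7-methoxy-1,3-dimethylspiro[4.5]deca-1,3,6-trien-8-one, 8 acrolein
Product: 9 3'-methoxy-1,3-dimethyl-4'-oxospiro[bicyclo[2.2.1]hept-2-ene-7,1'-cyclohex-2'-ene]-6-carbaldehyde (endo formyl shown; the vinylic C2' of ring A syn to the C5–C6 bridge)
Conditions: Me2AlCl (1.2 equiv), CH2Cl2, −78 °C; aq. HCl work-up
Reagents that add atoms: none
Why: Concerted, asynchronous [4πs+2πs] cycloaddition of the Me2AlCl-activated enal across C1 and C4 of the cyclopentadiene, its β-carbon bonding to the unsubstituted terminus C4 and its α-carbon to the methyl-bearing terminus C1 (Lewis-acid-promoted Diels–Alder reaction). The closest known reactions are Diels–Alder additions of acrylic dienophiles to 5,5-disubstituted and 1,5,5-trisubstituted cyclopentadienes, with acrolein used as an ethylene equivalent. The one ring that closes is the cyclopentane C1–C2–C3–C4–C5 of the target, formed suprafacially on both partners as the saturated five-membered ring of a bicyclo[2.2.1]heptene whose etheno bridge is kept only until step 11. The two new bridgehead stereocentres are necessarily cis to each other, and their configuration relative to the existing spiro carbon is fixed by the diene face that is attacked. The step needs attack on the face syn to the vinylic CH (C6) of ring A and anti to its CH2–CH2 arm (C10, C9), which the in-plane vinylic C–H and the lack of an axial hydrogen on that side should secure, while the CH2 arm projects hydrogens over the other face; −78 °C is used because the diene can undergo a thermal 1,5-vinyl shift. Regio- and endo/exo selectivity are not needed, since every such isomer should give the same compound 10 after loss of the formyl group.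

Step 5
Reactants: 9 3'-methoxy-1,3-dimethyl-4'-oxospiro[bicyclo[2.2.1]hept-2-ene-7,1'-cyclohex-2'-ene]-6-carbaldehyde
Product: 10 3'-methoxy-1,3-dimethylspiro[bicyclo[2.2.1]hept-2-ene-7,1'-cyclohex-2'-en]-4'-one
Conditions: RhCl(PPh3)3 (1.05 equiv), toluene, 110 °C
Reagents that add atoms: none
Why: Tsuji–Wilkinson decarbonylation replaces the secondary formyl group by hydrogen, which completes the use of acrolein as ethylene and touches no stereocentre of 10.

Step 6
Reactants: 10 3'-methoxy-1,3-dimethylspiro[bicyclo[2.2.1]hept-2-ene-7,1'-cyclohex-2'-en]-4'-one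
Product: 11 3'-methoxy-1,3-dimethylspiro[bicyclo[2.2.1]hept-2-ene-7,1'-cyclohexa-2',4'-dien]-4'-yl trifluoromethanesulfonate
Conditions: KN(SiMe3)2, THF, −78 °C; PhNTf2, −78 to 0 °C; H2O
Reagents that add atoms: N-phenylbis(trifluoromethanesulfonimide) O=S(=O)(N(c1ccccc1)S(=O)(=O)C(F)(F)F)C(F)(F)F
Why: The ketone can enolise only toward its CH2 side, the other α-carbon being the methoxy-bearing sp2 carbon, so O-sulfonylation of the potassium dienolate should give one dienyl triflate (enol triflate formation).

Step 7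
Reactants: 11 3'-methoxy-1,3-dimethylspiro[bicyclo[2.2.1]hept-2-ene-7,1'-cyclohexa-2',4'-dien]-4'-yl trifluoromethanesulfonate
Product: 12 methyl 3'-methoxy-1,3-dimethylspiro[bicyclo[2.2.1]hept-2-ene-7,1'-cyclohexa-2',4'-diene]-4'-carboxylate
Conditions: Pd(OAc)2 (5 mol %), 1,3-bis(diphenylphosphino)propane, CO (1 atm), MeOH, Et3N, DMF, 60 °C
Reagents that add atoms: carbon monoxide [C-]#[O+]; methanol CO
Why: Oxidative addition of the enol triflate to zerovalent palladium, CO insertion and methanolysis should install the methyl ester on the ring-A carbon para to the spiro centre (palladium-catalysed alkoxycarbonylation).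

Step 8
Reactants: 12 methyl 3'-methoxy-1,3-dimethylspiro[bicyclo[2.2.1]hept-2-ene-7,1'-cyclohexa-2',4'-diene]-4'-carboxylate
Product: 13 methyl 1,3-dimethyl-5'-oxospiro[bicyclo[2.2.1]hept-2-ene-7,1'-cyclohex-3'-ene]-4'-carboxylate
Conditions: 0.5 M HCl, THF, 0 °C
Reagents that add atoms: water O
Why: Protonation of the methyl enol ether at the carbon next to the spiro centre and hydrolysis (enol ether hydrolysis) should unveil the ketone and turn that vinylic CH into the ring CH2, while the ester-conjugated alkene stays and the hindered norbornene alkene is spared by the cold dilute acid.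

Step 9
Reactants: 13 methyl 1,3-dimethyl-5'-oxospiro[bicyclo[2.2.1]hept-2-ene-7,1'-cyclohex-3'-ene]-4'-carboxylate
Product: 14 methyl (5'S)-5'-hydroxy-1,3-dimethylspiro[bicyclo[2.2.1]hept-2-ene-7,1'-cyclohex-3'-ene]-4'-carboxylate
Conditions: (R)-2-methyl-CBS-oxazaborolidine (20 mol %), catecholborane, toluene, −78 °C; MeOH, aq. NaHCO3
Reagents that add atoms: none
Why: Corey–Bakshi–Shibata 1,2-reduction, in which the ester-bearing sp2 carbon acts as the large group and the CH2 as the small one, should set the (S) carbinol by catalyst control independently of the remote spiro centre.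

Step 10
Reactants: 14 methyl (5'S)-5'-hydroxy-1,3-dimethylspiro[bicyclo[2.2.1]hept-2-ene-7,1'-cyclohex-3'-ene]-4'-carboxylate
Product: 15 methyl (5'S)-5'-[(tert-butyldimethylsilyl)oxy]-1,3-dimethylspiro[bicyclo[2.2.1]hept-2-ene-7,1'-cyclohex-3'-ene]-4'-carboxylate
Conditions: TBSOTf, 2,6-lutidine, CH2Cl2, −78 to 0 °C
Reagents that add atoms: tert-butyldimethylsilyl trifluoromethanesulfonate CC(C)(C)[Si](C)(C)OS(=O)(=O)C(F)(F)F
Why: Silylation of the allylic alcohol (silyl ether protection) prevents its isomerisation or hemiketal formation in steps 11 to 14.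

Step 11
Reactants: 15 methyl (5'S)-5'-[(tert-butyldimethylsilyl)oxy]-1,3-dimethylspiro[bicyclo[2.2.1]hept-2-ene-7,1'-cyclohex-3'-ene]-4'-carboxylate
Product: 16 methyl 4-acetyl-9-[(tert-butyldimethylsilyl)oxy]-1-formyl-1-methylspiro[4.5]dec-7-ene-8-carboxylate (acetyl and formyl cis; other centres as in 22)
Conditions: O3, CH2Cl2–MeOH, NaHCO3, −78 °C (Sudan Red 7B end point); Me2S, −78 to 25 °C
Reagents that add atoms: ozone [O-][O+]=O
Why: Ozonolysis (Criegee mechanism, reductive work-up) should cleave the strained, electron-rich trisubstituted norbornene alkene in preference to the electron-poor enoate alkene, opening the temporary ring to a cis-1,3 keto aldehyde without touching a stereocentre.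

Step 12
Reactants: 16 methyl 4-acetyl-9-[(tert-butyldimethylsilyl)oxy]-1-formyl-1-methylspiro[4.5]dec-7-ene-8-carboxylate
Product: 17 methyl 4-acetyl-9-[(tert-butyldimethylsilyl)oxy]-1-methylspiro[4.5]dec-7-ene-8-carboxylate (acetyl and methyl trans)
Conditions: RhCl(PPh3)3 (1.1 equiv), PhCN, 130 °C
Reagents that add atoms: none
Why: Tsuji–Wilkinson decarbonylation proceeds with retention at carbon, also for angular α-quaternary aldehydes, so hydrogen should take the place of the formyl group on the face cis to acetyl and the former bridgehead methyl ends trans to it; the methyl ketone and enoate are inert.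

Step 13
Reactants: 17 methyl 4-acetyl-9-[(tert-butyldimethylsilyl)oxy]-1-methylspiro[4.5]dec-7-ene-8-carboxylate
Product: 18 methyl 9-[(tert-butyldimethylsilyl)oxy]-1-methyl-4-(prop-1-en-2-yl)spiro[4.5]dec-7-ene-8-carboxylate
Conditions: Zn, CH2Br2, TiCl4, THF–CH2Cl2, 0 to 25 °C
Reagents that add atoms: dibromomethane BrCBr
Why: Takai–Lombardo methylenation is non-basic, so the hindered methyl ketone should be converted without epimerising the adjacent ring CH and without attack on the ester.

Step 14
Reactants: 18 methyl 9-[(tert-butyldimethylsilyl)oxy]-1-methyl-4-(prop-1-en-2-yl)spiro[4.5]dec-7-ene-8-carboxylate, 19 1-bromo-3-methylbutan-2-one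
Product: 21 methyl (1S,4R,5S,9S)-9-[(tert-butyldimethylsilyl)oxy]-1-methyl-4-[(2R)-6-methyl-5-oxoheptan-2-yl]spiro[4.5]dec-7-ene-8-carboxylate, via B-alkyl-9-BBN 20 (not isolated)
Conditions: 9-BBN (1.3 equiv), THF, 0 to 25 °C; then 19, potassium 2,6-di-tert-butylphenoxide, THF, 0 °C
Reagents that add atoms: 9-borabicyclo[3.3.1]nonane B1C2CCCC1CCC2 (boron stays only in 20)
Why: Anti-Markovnikov hydroboration of the 1,1-disubstituted alkene, with the ring C–H eclipsing the double bond (A(1,3) strain) and attack anti to the quaternary spiro carbon, should deliver hydrogen to give the (R) methyl-bearing carbon, and the bromo enolate then forms a boron ate complex whose 1,2-alkyl migration (α-alkylation of an α-bromo ketone by a trialkylborane) completes the side chain; the enoate is too hindered and electron-poor for 9-BBN.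

Step 15
Reactants: 21 methyl (1S,4R,5S,9S)-9-[(tert-butyldimethylsilyl)oxy]-1-methyl-4-[(2R)-6-methyl-5-oxoheptan-2-yl]spiro[4.5]dec-7-ene-8-carboxylate
Product: 22 methyl (1S,4R,5S,9S)-9-hydroxy-1-methyl-4-[(2R)-6-methyl-5-oxoheptan-2-yl]spiro[4.5]dec-7-ene-8-carboxylate
Conditions: HF·pyridine, THF, 0 to 25 °C
Reagents that add atoms: none
Why: Fluoride-mediated silyl ether cleavage under weakly acidic conditions should free the allylic alcohol without retro-aldol or epimerisation next to the ketones.

Compound list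
1 | 3-methylcyclopent-2-en-1-one | CC1=CC(=O)CC1 | starting material
2 | 5-(hydroxymethylidene)-3-methylcyclopent-2-en-1-one | CC1=CC(=O)C(=CO)C1 | intermediate
3 | 1-methoxybut-3-en-2-one | COCC(=O)C=C | starting material
4 | (1S)-1-(4-methoxy-3-oxobutyl)-4-methyl-2-oxocyclopent-3-ene-1-carbaldehyde | O=C[C@]1(CCC(=O)COC)CC(C)=CC1=O | intermediate
5 | (5S)-7-methoxy-3-methylspiro[4.5]deca-2,6-diene-1,8-dione | CC1=CC(=O)[C@@]2(C1)C=C(OC)C(=O)CC2 | intermediate
6 | 1-hydroxy-7-methoxy-1,3-dimethylspiro[4.5]deca-2,6-dien-8-one (spiro carbon as in 5, either carbinol epimer) | CC1=CC(C)(O)[C@@]2(C1)C=C(OC)C(=O)CC2 | intermediate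
7 | (5S)-7-methoxy-1,3-dimethylspiro[4.5]deca-1,3,6-trien-8-one | CC1=CC(C)=C[C@@]12C=C(OC)C(=O)CC2 | intermediate
8 | acrolein (prop-2-enal) | C=CC=O | starting material
9 | 3'-methoxy-1,3-dimethyl-4'-oxospiro[bicyclo[2.2.1]hept-2-ene-7,1'-cyclohex-2'-ene]-6-carbaldehyde (endo formyl, C2' syn to C5–C6) | COC1=C[C@]2(CCC1=O)[C@H]3C(C)=C[C@]2(C)[C@H](C=O)C3 | intermediate
10 | 3'-methoxy-1,3-dimethylspiro[bicyclo[2.2.1]hept-2-ene-7,1'-cyclohex-2'-en]-4'-one (C2' syn to C5–C6) | COC1=C[C@]2(CCC1=O)[C@H]3C(C)=C[C@]2(C)CC3 | intermediate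
11 | 3'-methoxy-1,3-dimethylspiro[bicyclo[2.2.1]hept-2-ene-7,1'-cyclohexa-2',4'-dien]-4'-yl trifluoromethanesulfonate | COC1=C[C@]2(CC=C1OS(=O)(=O)C(F)(F)F)[C@H]3C(C)=C[C@]2(C)CC3 | intermediate
12 | methyl 3'-methoxy-1,3-dimethylspiro[bicyclo[2.2.1]hept-2-ene-7,1'-cyclohexa-2',4'-diene]-4'-carboxylate | COC(=O)C1=CC[C@@]2(C=C1OC)[C@H]3C(C)=C[C@]2(C)CC3 | intermediate
13 | methyl 1,3-dimethyl-5'-oxospiro[bicyclo[2.2.1]hept-2-ene-7,1'-cyclohex-3'-ene]-4'-carboxylate | COC(=O)C1=CC[C@@]2(CC1=O)[C@H]3C(C)=C[C@]2(C)CC3 | intermediate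
14 | methyl (5'S)-5'-hydroxy-1,3-dimethylspiro[bicyclo[2.2.1]hept-2-ene-7,1'-cyclohex-3'-ene]-4'-carboxylate | COC(=O)C1=CC[C@@]2(C[C@@H]1O)[C@H]3C(C)=C[C@]2(C)CC3 | intermediate
15 | methyl (5'S)-5'-[(tert-butyldimethylsilyl)oxy]-1,3-dimethylspiro[bicyclo[2.2.1]hept-2-ene-7,1'-cyclohex-3'-ene]-4'-carboxylate | COC(=O)C1=CC[C@@]2(C[C@@H]1O[Si](C)(C)C(C)(C)C)[C@H]3C(C)=C[C@]2(C)CC3 | intermediate
16 | methyl 4-acetyl-9-[(tert-butyldimethylsilyl)oxy]-1-formyl-1-methylspiro[4.5]dec-7-ene-8-carboxylate (acetyl and formyl cis) | COC(=O)C1=CC[C@@]2(C[C@@H]1O[Si](C)(C)C(C)(C)C)[C@@H](C(C)=O)CC[C@]2(C=O)C | intermediate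
17 | methyl 4-acetyl-9-[(tert-butyldimethylsilyl)oxy]-1-methylspiro[4.5]dec-7-ene-8-carboxylate (acetyl and methyl trans) | COC(=O)C1=CC[C@@]2(C[C@@H]1O[Si](C)(C)C(C)(C)C)[C@@H](C(C)=O)CC[C@@H]2C | intermediate
18 | methyl 9-[(tert-butyldimethylsilyl)oxy]-1-methyl-4-(prop-1-en-2-yl)spiro[4.5]dec-7-ene-8-carboxylate | COC(=O)C1=CC[C@@]2(C[C@@H]1O[Si](C)(C)C(C)(C)C)[C@@H](C(C)=C)CC[C@@H]2C | intermediate
19 | 1-bromo-3-methylbutan-2-one | CC(C)C(=O)CBr | starting material
20 | methyl 4-[(2R)-1-(9-borabicyclo[3.3.1]nonan-9-yl)propan-2-yl]-9-[(tert-butyldimethylsilyl)oxy]-1-methylspiro[4.5]dec-7-ene-8-carboxylate | COC(=O)C1=CC[C@@]2(C[C@@H]1O[Si](C)(C)C(C)(C)C)[C@@H]([C@H](C)CB3C4CCCC3CCC4)CC[C@@H]2C | intermediate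
21 | methyl (1S,4R,5S,9S)-9-[(tert-butyldimethylsilyl)oxy]-1-methyl-4-[(2R)-6-methyl-5-oxoheptan-2-yl]spiro[4.5]dec-7-ene-8-carboxylate | COC(=O)C1=CC[C@@]2(C[C@@H]1O[Si](C)(C)C(C)(C)C)[C@@H]([C@H](C)CCC(=O)C(C)C)CC[C@@H]2C | intermediate
22 | methyl (1S,4R,5S,9S)-9-hydroxy-1-methyl-4-[(2R)-6-methyl-5-oxoheptan-2-yl]spiro[4.5]dec-7-ene-8-carboxylate | COC(=O)C1=CC[C@@]2(C[C@@H]1O)[C@@H]([C@H](C)CCC(=O)C(C)C)CC[C@@H]2C | target

Total step count: 15. Longest linear sequence: 15 steps (1 to 22).

Steps most likely to fail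

Step 4. The two faces of the spiro diene may be poorly discriminated, bond formation at the methyl-bearing terminus may be slow, and the diene may rearrange by a 1,5-vinyl shift. The fallback moves the control element onto the dienophile and sets out from 7. Et2AlCl-promoted cycloaddition with commercial (S)-3-acryloyl-4-benzyloxazolidin-2-one (chelated imide, endo addition, acyl carbon bonding to the methyl-bearing terminus) should select the diene face by reagent control and give the N-acyl oxazolidinone F3. LiOH/H2O2 would cleave the auxiliary to the norbornene carboxylic acid F4. Conversion with oxalyl chloride and the sodium salt of N-hydroxypyridine-2-thione to the thiohydroxamate ester F5, followed by t-BuSH under visible light (Barton decarboxylation), would return to the route at 10.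

Step 2. Face selection in the C–C bond formation at the quaternary carbon may be low, and the formyl group may be lost by retro-Claisen cleavage. The fallback uses a covalently bound chiral amine and sets out from 2. Condensation with (R)-1-phenylethylamine would give the enaminone F1, whose auxiliary-controlled Michael addition to 3 would give the imine F2. Aqueous acetic acid hydrolysis would give 4, which is cyclised with TsOH as before, so the fallback comes back at 5.

Step 14. Face selection in the hydroboration may be poor, and migration of the β-branched alkyl group from boron may be slow. The fallback sets the methyl-bearing carbon by catalyst control and sets out from 17. Kinetic enolisation (KN(SiMe3)2, PhNTf2) would give the terminal enol triflate F6. Reductive Heck coupling with commercial 4-methylpent-1-en-3-one (Pd(OAc)2, PPh3, HCO2H, Et3N, DMF) would give the 1,1-disubstituted alkene F7. Asymmetric hydrogenation with [Ir(cod)(L)]B[3,5-(CF3)2C6H3]4 (L = a chiral phosphinooxazoline, H2, CH2Cl2), which should reduce the terminal alkene faster than the trisubstituted enoate, would come back to the route at 21.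

Further compounds
F1 | step 2 | 3-methyl-5-({[(1R)-1-phenylethyl]amino}methylidene)cyclopent-2-en-1-one | CC1=CC(=O)C(=CN[C@H](C)c2ccccc2)C1
F2 | step 2 | N-[(1R)-1-phenylethyl]imine of (1S)-1-(4-methoxy-3-oxobutyl)-4-methyl-2-oxocyclopent-3-ene-1-carbaldehyde | O=C1C=C(C)C[C@@]1(CCC(=O)COC)C=N[C@H](C)c1ccccc1
F3 | step 4 | (4S)-4-benzyl-3-{[3'-methoxy-1,3-dimethyl-4'-oxospiro[bicyclo[2.2.1]hept-2-ene-7,1'-cyclohex-2'-en]-6-yl]carbonyl}oxazolidin-2-one (endo) | COC1=C[C@]2(CCC1=O)[C@H]3C(C)=C[C@]2(C)[C@H](C(=O)N4[C@@H](Cc5ccccc5)COC4=O)C3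
F4 | step 4 | 3'-methoxy-1,3-dimethyl-4'-oxospiro[bicyclo[2.2.1]hept-2-ene-7,1'-cyclohex-2'-ene]-6-carboxylic acid (endo) | COC1=C[C@]2(CCC1=O)[C@H]3C(C)=C[C@]2(C)[C@H](C(=O)O)C3
F5 | step 4 | 2-thioxopyridin-1(2H)-yl ester of F4 | COC1=C[C@]2(CCC1=O)[C@H]3C(C)=C[C@]2(C)[C@H](C(=O)ON4C=CC=CC4=S)C3
F6 | step 14 | methyl 9-[(tert-butyldimethylsilyl)oxy]-1-methyl-4-{1-[(trifluoromethanesulfonyl)oxy]ethenyl}spiro[4.5]dec-7-ene-8-carboxylate | COC(=O)C1=CC[C@@]2(C[C@@H]1O[Si](C)(C)C(C)(C)C)[C@@H](C(=C)OS(=O)(=O)C(F)(F)F)CC[C@@H]2C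
F7 | step 14 | methyl 9-[(tert-butyldimethylsilyl)oxy]-1-methyl-4-(6-methyl-5-oxohept-1-en-2-yl)spiro[4.5]dec-7-ene-8-carboxylate | COC(=O)C1=CC[C@@]2(C[C@@H]1O[Si](C)(C)C(C)(C)C)[C@@H](C(=C)CCC(=O)C(C)C)CC[C@@H]2C
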